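Target had reached 56.0 % of the starting material charged by 61 min in the west run and 61.8 % at that time in the north run, and you asked me for a quick number on the north-west flask, which carries more partner.

| flask | starting material | partner | time |
|---|---|---|---|
| west | 0.250 M | 0.300 M |  |
| south-east | 0.750 M | 0.300 M |  |
| north | 0.250 M | 0.450 M |  |
| north-west | 0.250 M | 0.900 M | 61 min |

- west run (time / min: [target] / M): 2.4: 0.0013; 4.2: 0.0033; 7.1: 0.0078; 12: 0.0215; 21: 0.0454; 36: 0.0879; 61: 0.1401
- south-east run (time / min: [target] / M): 2.4: 0.0054; 4.2: 0.0102; 7.1: 0.0251; 12: 0.0557; 21: 0.1233; 36: 0.2122; 61: 0.2595
- north run (time / min: [target] / M): 2.4: 0.0024; 4.2: 0.0029; 7.1: 0.0098; 12: 0.0227; 21: 0.0537; 36: 0.1010; 61: 0.1544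

(readings scatter by 0.001 M)

- Overall: starting material + partner -> target.
- Constant volume, constant temperature.
- Readings of a species count what is bound in complexes too.
- "The second partner" is partner.
- An order is taken over about fifteen percent of the charge, up and down.

* how the opening rate goes with [partner] round the charge of the west run: the exponent of the rate at two percent of starting material gone to target
* how the opening rate goes with [starting material] round the charge of the west run: the exponent of the rate at two percent of starting material gone to target (one fixed amount of target, the same in the runs compared)
* target in the north-west run at 61 min, as a share of the starting material charged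

I replaced each curve by one mean figure, its turns: the natural logarithm of what was charged over what was left. Turns grow evenly in time when a fixed share of what is left goes each minute. The west run stood at 0.822 turns and the north run at 0.961, so 1.50 times the partner gave 1.17 times the turns. That made 0.386 my mean partner exponent, the power of the partner charge that carries one run's turns to the other's, an apparent order over the whole run.

I checked the error of that mean at 36 min, where the same reckoning gave 0.438, and I read no trend into that gap of 0.0520. Carried from the north run to twice its partner, my exponent of 0.386 gave 1.26 turns, which is 71.5 % of the charge.

Your forecast stood at 72 %, within 62 % to 82 %, with orders of 0.4 in partner and 0.7 in starting material: “The 1.5× partner run (north) is only about 1.15–1.2× faster, so the order in partner is about 0.4”. Our two figures lie together, but they come from the same readings, so that checks nothing.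

The north-west flask gave 68.1 %, with opening orders of 0.31 in partner and 0.60 in starting material. The steps behind the readings were these:

    starting material ⇌ intermediate + by-product (0.02262 min⁻¹, 0.02718 L mol⁻¹ min⁻¹)
    intermediate + partner → target (0.5646 L mol⁻¹ min⁻¹)
    partner → lost reagent (0.008940 min⁻¹)
    2 partner ⇌ idle reagent dimer, settled at all times (4.820 L mol⁻¹)

The west and north runs reached half of the starting material charged at 52.8 min and 45.8 min. Equal turns in those times give a mean partner exponent of 0.352. The north-west result stands at 1.14 turns, so from the north run to the north-west run the exponent came to 0.250, lower than the 0.386 I carried.

(The earlier runs and the new flask are calculated for an exercise, and the scatter is random.)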